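**Plan**
- Retrosynthetic cuts: (a) the aryl–C(=O) bond (Weinreb amide + 2,4-dimethoxyphenyllithium). (b) The C3=C4 double bond, back to the saturated isochroman-3-carboxylate. (c) Both ring bonds of C3 (O2–C3 and C3–C4), which removes C3 as the carbene :CH–CO2Et. (d) One benzylic C–O bond of the remaining phthalan (diol), then back through 5,6-dimethoxyphthalide to its aryl–CH2 bond (veratric acid + CH2O).
- Enabling feature: in the pyran ring, C1 and C4 are both benzylic and sit on the neighbouring fusion atoms C8a and C4a, and the 6,7-dimethoxy pattern puts each para to one OMe. Without C3 the ring is therefore C2v-symmetric 5,6-dimethoxyphthalan, with one ether oxygen and two identical p-methoxybenzyl-type C–O bonds. This suits oxonium ylide formation and a [1,2]-shift.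
- Forward order: the dimethoxyarene is bought as veratric acid. The five-membered O-ring follows (steps 1–3: lactone, diol, cyclic ether). One-carbon insertion then gives the six-membered O-ring and brings in the acyl carbon (step 4). C3=C4 follows (step 5) and the second arene is joined last (steps 6–7).
- The carbene carries an ester rather than the 2,4-dimethoxybenzoyl group, because an o-methoxyaryl diazoketone would trap its own carbenoid as a five-membered oxonium ylide (benzofuranone pathway).
- Stereochemistry: the target is achiral. The only stereocentre on the way (C3 after step 4) is racemic and is erased in step 5.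

Key step: step 4

Assumption: the target has no stereocentre, and its only non-aromatic C=C is locked in the ring. It is therefore achiral and no enantiomer has to be selected.

**Step 1**
Reactants: 1 veratric acid (3,4-dimethoxybenzoic acid); 2 formaldehyde (37% aqueous solution)
Product: 4 5,6-dimethoxy-2-benzofuran-1(3H)-one (5,6-dimethoxyphthalide), via 2-(hydroxymethyl)-4,5-dimethoxybenzoic acid 3 (not isolated)
Conditions: 37% aq CH2O, conc. HCl, 70–90 °C
Reagents that add atoms: none
Why: Acid-mediated hydroxymethylation of the arene (Blanc/Lederer–Manasse-type electrophilic aromatic substitution) followed by lactonisation of 3 is the classical entry to this phthalide; attack is expected at C6 of 1, para to the 3-methoxy group and unhindered, and the ortho carboxyl group traps the new benzylic centre at once, so one CH2O is taken up and diarylmethane formation is held back.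

**Step 2**
Reactants: 4 5,6-dimethoxy-2-benzofuran-1(3H)-one
Product: 5 (4,5-dimethoxybenzene-1,2-diyl)dimethanol
Conditions: LiAlH4, THF, 0 °C to reflux; then H2O, 15% aq NaOH, H2O
Reagents that add atoms: none
Why: Standard LiAlH4 reduction of a lactone to the diol; the aryl methyl ethers are inert to hydride.

**Step 3**
Reactants: 5 (4,5-dimethoxybenzene-1,2-diyl)dimethanol
Product: 7 5,6-dimethoxy-1,3-dihydro-2-benzofuran (5,6-dimethoxyphthalan), via [2-(hydroxymethyl)-4,5-dimethoxyphenyl]methyl 4-methylbenzenesulfonate 6 (not isolated)
Conditions: NaH (2.2 equiv), THF, 0 °C; TsCl (1.0 equiv), 0 °C to rt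
Reagents that add atoms: 4-toluenesulfonyl chloride, Cc1ccc(S(=O)(=O)Cl)cc1 (Ts in 6 only)
Why: One-pot monosulfonylation and intramolecular Williamson etherification; either hydroxyl of the symmetric diol may be tosylated, and the neighbouring alkoxide should displace the very reactive p-methoxybenzyl-type tosylate by 5-exo-tet closure faster than a second tosylation, under basic conditions that avoid cationic oligomerisation.

**Step 4**
Reactants: 7 5,6-dimethoxy-1,3-dihydro-2-benzofuran; 8 ethyl diazoacetate
Product: 10 ethyl (±)-6,7-dimethoxy-3,4-dihydro-1H-isochromene-3-carboxylate, via 2-(2-ethoxy-2-oxoethan-1-id-1-yl)-5,6-dimethoxy-1,3-dihydro-2-benzofuran-2-ium (oxonium ylide) 9 (not isolated)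
Conditions: Cu(hfacac)2 (5 mol %), 8 (1.5 equiv, syringe pump, 8 h), ClCH2CH2Cl, 80 °C
Reagents that add atoms: none
Why: Proposed new method: the electrophilic copper carbenoid from 8 is captured by the only sp3 ether oxygen of 7 to give oxonium ylide 9, whose O–CH2Ar bond breaks (p-methoxybenzyl-type radical or cation paired with the captodative α-oxy ester radical or enolate) and whose ends recombine at carbon, a net [1,2]-Stevens shift that places one CH(CO2Et) unit into the C–O bond. The closest known reaction types are the carbenoid one-carbon ring expansions of oxetanes to tetrahydrofurans and of 2-aryl-1,3-dioxolanes to 1,4-dioxanes, and the insertion of diazoacetate-derived carbenes into the benzylic C–O bond of acyclic benzyl ethers; an unstrained phthalan has not been used in this way. The six-membered ring closes by collapse of a tethered 1,6-biradical (or zwitterion), so the fragments cannot diffuse apart as in acyclic Stevens shifts, and the five-membered ring grows by exactly one carbon. The new stereocentre C3 is not controlled (achiral catalyst, racemate) and need not be, because step 5 turns it into an sp2 carbon. Site selectivity is no issue because 7 is C2v-symmetric and both C–O bonds are identical; chemoselectivity for ylide formation over benzylic C–H insertion, arene cyclopropanation and carbene dimerisation is sought with an acceptor-only carbenoid, an electron-poor copper(II) catalyst and slow addition of 8. A second insertion should be held back because the ring oxygen of 10 is hindered and made less basic by the adjacent ester, and a Sommelet–Hauser-type [2,3]-shift is shut out because it would give a meta-bridged ring.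

**Step 5**
Reactants: 10 ethyl (±)-6,7-dimethoxy-3,4-dihydro-1H-isochromene-3-carboxylate
Product: 13 ethyl 6,7-dimethoxy-1H-isochromene-3-carboxylate, via ethyl 6,7-dimethoxy-3-(phenylselanyl)-3,4-dihydro-1H-isochromene-3-carboxylate 11 (not isolated), via ethyl 6,7-dimethoxy-3-(phenylseleninyl)-3,4-dihydro-1H-isochromene-3-carboxylate 12 (not isolated)
Conditions: LDA, THF, −78 °C; PhSeBr, −78 °C; then AcOH, 30% aq H2O2, 0 °C to rt (one pot)
Reagents that add atoms: phenylselenyl bromide, Br[Se]c1ccccc1 (PhSe in 11 and 12 only); hydrogen peroxide, OO (O in 12 only)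
Why: Reich selenoxide dehydrogenation, known for tetrahydropyran-2-carboxylates; the ester enolate (C3–H is the only acidic C–H) is selenenylated at C3, and selenoxide 12 should syn-eliminate below room temperature towards C4, the only neighbour of C3 that bears hydrogen, which erases the stereocentre.

**Step 6**
Reactants: 13 ethyl 6,7-dimethoxy-1H-isochromene-3-carboxylate
Product: 14 N,6,7-trimethoxy-N-methyl-1H-isochromene-3-carboxamide (Weinreb amide)
Conditions: MeNH(OMe)·HCl, i-PrMgCl, THF, −20 to 0 °C
Reagents that add atoms: N,O-dimethylhydroxylamine hydrochloride, CNOC.Cl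
Why: Weinreb amide formation by aminolysis of the ester with the chloromagnesium amide made in situ, a protocol that tolerates enoates; here there is no α-hydrogen to interfere.

**Step 7**
Reactants: 14 N,6,7-trimethoxy-N-methyl-1H-isochromene-3-carboxamide; 15 1-bromo-2,4-dimethoxybenzene
Product: 17 (2,4-dimethoxyphenyl)(6,7-dimethoxy-1H-isochromen-3-yl)methanone (target), via 2,4-dimethoxyphenyllithium 16 (not isolated)
Conditions: 15, n-BuLi, THF, −78 °C; then 14, −78 to 0 °C; sat. aq NH4Cl
Reagents that add atoms: n-butyllithium, [Li]CCCC (Li in 16 only)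
Why: Br/Li exchange fixes lithium at C1 of the ring (direct lithiation of 1,3-dimethoxybenzene would go to C2 between the methoxy groups), and the Weinreb ketone synthesis stops at the chelated tetrahedral adduct, which releases the ketone only on quench.

**Compound list**
1 | veratric acid (3,4-dimethoxybenzoic acid) | COc1ccc(C(=O)O)cc1OC | starting material
2 | formaldehyde (37% aqueous solution) | C=O | starting material
3 | 2-(hydroxymethyl)-4,5-dimethoxybenzoic acid | COc1cc(CO)c(C(=O)O)cc1OC | intermediate (not isolated)
4 | 5,6-dimethoxy-2-benzofuran-1(3H)-one (5,6-dimethoxyphthalide) | COc1cc2c(cc1OC)C(=O)OC2 | intermediate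
5 | (4,5-dimethoxybenzene-1,2-diyl)dimethanol | COc1cc(CO)c(CO)cc1OC | intermediate
6 | [2-(hydroxymethyl)-4,5-dimethoxyphenyl]methyl 4-methylbenzenesulfonate | COc1cc(CO)c(COS(=O)(=O)c2ccc(C)cc2)cc1OC | intermediate (not isolated)
7 | 5,6-dimethoxy-1,3-dihydro-2-benzofuran | COc1cc2c(cc1OC)COC2 | intermediate
8 | ethyl diazoacetate | CCOC(=O)C=[N+]=[N-] | starting material
9 | oxonium ylide of 7 with ethoxycarbonylcarbene | CCOC(=O)[CH-][O+]1Cc2cc(OC)c(OC)cc2C1 | intermediate (not isolated)
10 | ethyl (±)-6,7-dimethoxy-3,4-dihydro-1H-isochromene-3-carboxylate | CCOC(=O)C1Cc2cc(OC)c(OC)cc2CO1 | intermediate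
11 | ethyl (±)-6,7-dimethoxy-3-(phenylselanyl)-3,4-dihydro-1H-isochromene-3-carboxylate | CCOC(=O)C1([Se]c2ccccc2)Cc2cc(OC)c(OC)cc2CO1 | intermediate (not isolated)
12 | ethyl 6,7-dimethoxy-3-(phenylseleninyl)-3,4-dihydro-1H-isochromene-3-carboxylate (mixture of stereoisomers) | CCOC(=O)C1([Se](=O)c2ccccc2)Cc2cc(OC)c(OC)cc2CO1 | intermediate (not isolated)
13 | ethyl 6,7-dimethoxy-1H-isochromene-3-carboxylate | CCOC(=O)C1=Cc2cc(OC)c(OC)cc2CO1 | intermediate
14 | N,6,7-trimethoxy-N-methyl-1H-isochromene-3-carboxamide | CON(C)C(=O)C1=Cc2cc(OC)c(OC)cc2CO1 | intermediate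
15 | 1-bromo-2,4-dimethoxybenzene | COc1ccc(Br)c(OC)c1 | starting material
16 | 2,4-dimethoxyphenyllithium | [Li]c1ccc(OC)cc1OC | intermediate (not isolated)
17 | (2,4-dimethoxyphenyl)(6,7-dimethoxy-1H-isochromen-3-yl)methanone | COc1ccc(C(=O)C2=Cc3cc(OC)c(OC)cc3CO2)c(OC)c1 | target

Total step count: 7. Longest linear sequence: 7 steps (1 to 17).

**Steps most likely to fail**

**Step 4 (Proposed new method).**
- Risk: the carbenoid may be used up by dimerisation, benzylic C–H insertion or attack on the electron-rich arene before the ether oxygen captures it. Alternatively, the unstrained ylide may revert instead of rearranging.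
- Fallback (known chemistry): it sets out from 5 and comes back at 13. The ring is still made by a 5→6 expansion, but by oxygen insertion instead of carbon insertion.
- Diol 5 would be converted with PBr3 (CH2Cl2, 0 °C) into 1,2-bis(bromomethyl)-4,5-dimethoxybenzene F1.
- This dibromide would doubly alkylate TosMIC (aq NaOH/CH2Cl2, Bu4NI) to give 2-isocyano-5,6-dimethoxy-2-tosylindane F2.
- Acid hydrolysis (HCl, THF) gives 5,6-dimethoxyindan-2-one F3.
- Baeyer–Villiger oxidation of this symmetric ketone (mCPBA, NaHCO3, CH2Cl2) can give only 6,7-dimethoxyisochroman-3-one F4.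
- O-phosphorylation of its benzylic lactone enolate (KHMDS, (PhO)2P(O)Cl, THF, −78 °C) gives 6,7-dimethoxy-1H-isochromen-3-yl diphenyl phosphate F5.
- Palladium-catalysed ethoxycarbonylation of this ketene acetal phosphate (Pd(PPh3)4, CO 1 atm, EtOH, Et3N, DMF) gives 13.

**Step 5.**
- Risk: selenenylation at the fully substituted C3 may be slow. Peroxide or perseleninic acid may also over-oxidise the electron-rich enol ether or the benzylic C1 position.
- Fallback: it sets out from 10 and comes back at 17. The dehydrogenation is moved to the ketone stage and needs no peroxide.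
- Ester 10 would be converted (MeNH(OMe)·HCl, i-PrMgCl) into N,6,7-trimethoxy-N-methyl-3,4-dihydro-1H-isochromene-3-carboxamide F6.
- Addition of 16 gives (2,4-dimethoxyphenyl)(6,7-dimethoxy-3,4-dihydro-1H-isochromen-3-yl)methanone F7, which can enolise only at C3.
- Soft enolisation (TMSOTf, Et3N, CH2Cl2) gives its trimethylsilyl enol ether F8.
- Saegusa–Ito oxidation (Pd(OAc)2, MeCN) gives 17.

**Step 7.**
- Risk: the hindered aryllithium may add in conjugate fashion at C4, deprotonate C1, or add incompletely to the amide.
- Fallback: it sets out from 14 and comes back at 17.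
- DIBAL-H (THF, −78 °C) reduces 14 to 6,7-dimethoxy-1H-isochromene-3-carbaldehyde F9.
- This more electrophilic carbonyl takes up 16 by 1,2-addition to give (2,4-dimethoxyphenyl)(6,7-dimethoxy-1H-isochromen-3-yl)methanol F10.
- Neutral oxidation of this allylic, benzylic alcohol (MnO2, CH2Cl2) gives 17.

**Further compounds**
F1 | step 4 | 1,2-bis(bromomethyl)-4,5-dimethoxybenzene | COc1cc(CBr)c(CBr)cc1OC
F2 | step 4 | 2-isocyano-5,6-dimethoxy-2-(4-methylphenyl)sulfonyl-2,3-dihydro-1H-indene | COc1cc2c(cc1OC)CC([N+]#[C-])(S(=O)(=O)c1ccc(C)cc1)C2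
F3 | step 4 | 5,6-dimethoxyindan-2-one | COc1cc2c(cc1OC)CC(=O)C2
F4 | step 4 | 6,7-dimethoxyisochroman-3-one | COc1cc2c(cc1OC)COC(=O)C2
F5 | step 4 | 6,7-dimethoxy-1H-isochromen-3-yl diphenyl phosphate | COc1cc2c(cc1OC)COC(OP(=O)(Oc1ccccc1)Oc1ccccc1)=C2
F6 | step 5 | (±)-N,6,7-trimethoxy-N-methyl-3,4-dihydro-1H-isochromene-3-carboxamide | CON(C)C(=O)C1Cc2cc(OC)c(OC)cc2CO1
F7 | step 5 | (±)-(2,4-dimethoxyphenyl)(6,7-dimethoxy-3,4-dihydro-1H-isochromen-3-yl)methanone | COc1ccc(C(=O)C2Cc3cc(OC)c(OC)cc3CO2)c(OC)c1
F8 | step 5 | trimethylsilyl enol ether of F7 (E/Z not defined) | COc1ccc(C(O[Si](C)(C)C)=C2Cc3cc(OC)c(OC)cc3CO2)c(OC)c1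
F9 | step 7 | 6,7-dimethoxy-1H-isochromene-3-carbaldehyde | O=CC1=Cc2cc(OC)c(OC)cc2CO1
F10 | step 7 | (±)-(2,4-dimethoxyphenyl)(6,7-dimethoxy-1H-isochromen-3-yl)methanol | COc1ccc(C(O)C2=Cc3cc(OC)c(OC)cc3CO2)c(OC)c1
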